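**Plan** (labdane numbering: ring A = C1–C5, C10; ring B = C5–C10; C17 = exocyclic CH2 on C8; side chain C11(OAc)–C12H2–butenolide C13–C16)
1. Retrosynthesis cuts C13=C14 of the butenolide (ring-closing metathesis), then C11–C12 (Barbier allylation of the C11 aldehyde, albicanal), then ring B at C6–C7 and C8–C9 together.
2. The C7–C8 unit leaves as a chloroacetyl group (C8 as ketone, methylenated afterwards); this gives monocyclic ring-A ester 6, which goes back to 2,2,6-trimethylcyclohexanone by enolate allylation at C10.
3. Forward: ring A is bought, ring B is closed in step 5 (one flask, two stages), the butenolide ring is closed last.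
4. Enabling feature: C9 is the only enolisable carbon of 6 (alpha to the C11 ester), so it can be acylated (C8–C9); C6 is the free CH2 end of the C5=C6 alkene whose inner carbon C5 lies between quaternary C4 and C10, so the C7 alpha-keto radical must close 6-endo on C6 (C6–C7) and leaves a C5 radical inside the new decalin.
5. Stereochemistry: C10 from the chiral ligand in the palladium allylation; C5 from hydrogen-atom transfer to the ring-fusion radical anti to the axial C4 and C10 methyls; C9 by equilibration of the beta-keto ester (equatorial); C11 by CBS reduction of the C11 ketone.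

Key step: step 5

Step 1
Reactants: 1 2,2,6-trimethylcyclohexanone; 2 allyl chloroformate
Product: 3 allyl 2,6,6-trimethylcyclohex-1-en-1-yl carbonate
Conditions: LiN(SiMe3)2, TMEDA, THF, −78 to 0 °C; then 2, −78 °C
Reagents that add atoms: none
Why: Only one alpha carbon of 1 carries a proton, so a single tetrasubstituted lithium enolate forms and is O-acylated by the chloroformate (enol carbonate formation); no stereocenter is set.

Step 2
Reactants: 3 allyl 2,6,6-trimethylcyclohex-1-en-1-yl carbonate
Product: 4 (2R)-2,6,6-trimethyl-2-(prop-2-en-1-yl)cyclohexan-1-one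
Conditions: Pd2(dba)3 (cat.), (R)-t-Bu-PHOX (cat.), THF, 25 °C
Reagents that add atoms: none
Why: Decarboxylative asymmetric allylic alkylation (Tsuji–Trost type): zerovalent palladium ionises the allyl carbonate, CO2 is lost, and the chiral P,N-ligand (enantiomer chosen to give the R ketone) selects the enolate face that is allylated, setting the C10 quaternary centre.

Step 3
Reactants: 4 (2R)-2,6,6-trimethyl-2-(prop-2-en-1-yl)cyclohexan-1-one
Product: 5 methyl 2-[(1R)-1,3,3-trimethyl-2-oxocyclohexyl]acetate
Conditions: O3, NaOH, MeOH/CH2Cl2, −78 °C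
Reagents that add atoms: ozone O=[O+][O-]; methanol CO
Why: Ozonolysis in basic methanol should convert the terminal alkene directly into the methyl ester (the carbonyl oxide is trapped by methanol and the aldehyde hemiacetal is oxidised by ozone), which shortens the allyl group to the C9–C11 acetate arm while the ketone, which has no alpha hydrogen, and C10 stay untouched.

Step 4
Reactants: 5 methyl 2-[(1R)-1,3,3-trimethyl-2-oxocyclohexyl]acetate
Product: 6 methyl 2-[(1R)-1,3,3-trimethyl-2-methylidenecyclohexyl]acetate
Conditions: Zn, CH2Br2, TiCl4, THF/CH2Cl2, 0 to 25 °C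
Reagents that add atoms: dibromomethane BrCBr
Why: Takai–Lombardo methylenation: the non-basic zinc/titanium methylene reagent reacts with ketones but not with esters and should install the exocyclic C5=C6 alkene; no stereocenter is formed.

Step 5
Reactants: 6 methyl 2-[(1R)-1,3,3-trimethyl-2-methylidenecyclohexyl]acetate; 7 2-chloro-N-methoxy-N-methylacetamide
Product: 9 methyl (1R,4aS,8aS)-5,5,8a-trimethyl-2-oxodecahydronaphthalene-1-carboxylate, via chloro keto ester 8 (not isolated)
Conditions: LiN(i-Pr)2, THF, −78 °C; 7, −78 to −20 °C; AcOH; then Bu3SnH, AIBN (cat.), PhH, 80 °C, slow addition (one flask)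
Reagents that add atoms: none
Why: The lithium enolate of 6 (enolisable only at C9) adds to the carbonyl of 7 to give a chelated tetrahedral adduct that collapses on quench to the gamma-chloro beta-keto ester 8 (C8–C9 bond); Bu3Sn• then abstracts chlorine, the C7 alpha-keto radical adds to the CH2 terminus C6 of the exocyclic alkene (C6–C7 bond), and the tertiary C5 radical is reduced by Bu3SnH. The closest known reaction types are the acylation of ester enolates with N-methoxy-N-methylamides (crossed Claisen condensation) and the tin hydride mediated cyclisation of 2-oxoalkyl radicals onto alkenes to give cyclohexanones. Ring B closes in the 6-endo-trig mode, which is normal when the carbonyl lies inside the forming ring and is enforced here because 5-exo attack at C5 would build a carbon between quaternary C4 and C10. C5 is set by hydrogen-atom transfer to the decalinyl radical from the alpha face, anti to the axial methyls on C10 and C4, giving the trans ring fusion; C9 lies between two carbonyls and should settle by enolisation with the ester equatorial (H alpha); C10 is carried from 4. The step needs C-acylation and not O-acylation or chloride displacement (secured by the lithium enolate at low temperature and the stable tetrahedral adduct, which also prevents a second addition), and ring closure before reduction of the C7 radical (secured by slow addition of Bu3SnH at high dilution).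

Step 6
Reactants: 9 methyl (1R,4aS,8aS)-5,5,8a-trimethyl-2-oxodecahydronaphthalene-1-carboxylate
Product: 10 methyl (1S,4aS,8aS)-5,5,8a-trimethyl-2-methylidenedecahydronaphthalene-1-carboxylate
Conditions: Zn, CH2Br2, TiCl4, THF/CH2Cl2, 0 to 25 °C
Reagents that add atoms: dibromomethane BrCBr
Why: Takai–Lombardo methylenation should turn the C8 ketone (the oxidation-level helper of step 5) into the exocyclic C8=C17 alkene without base, so the beta-keto ester is not lost as its enolate and the equatorial C9 ester is neither epimerised nor brought into conjugation.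

Step 7
Reactants: 10 methyl (1S,4aS,8aS)-5,5,8a-trimethyl-2-methylidenedecahydronaphthalene-1-carboxylate
Product: 11 [(1S,4aS,8aS)-5,5,8a-trimethyl-2-methylidenedecahydronaphthalen-1-yl]methanol (albicanol)
Conditions: LiAlH4, Et2O, 0 °C
Reagents that add atoms: none
Why: Hydride reduction of the ester to the primary alcohol leaves the hindered 1,1-disubstituted alkene and all stereocenters untouched.

Step 8
Reactants: 11 [(1S,4aS,8aS)-5,5,8a-trimethyl-2-methylidenedecahydronaphthalen-1-yl]methanol
Product: 12 (1S,4aS,8aS)-5,5,8a-trimethyl-2-methylidenedecahydronaphthalene-1-carbaldehyde (albicanal)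
Conditions: Dess–Martin periodinane, pyridine, CH2Cl2, 0 °C
Reagents that add atoms: none
Why: Dess–Martin oxidation under buffered conditions should give the beta,gamma-unsaturated aldehyde without epimerising C9 or moving the alkene into conjugation; the aldehyde is used at once.

Step 9
Reactants: 13 2-(bromomethyl)acrylic acid; 14 allyl alcohol
Product: 15 prop-2-en-1-yl 2-(bromomethyl)prop-2-enoate
Conditions: H2SO4 (cat.), benzene, reflux, Dean–Stark trap
Reagents that add atoms: none
Why: Fischer esterification with azeotropic removal of water, the standard way to esters of this acid, provides the allyl ester needed for the final ring closure.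

Step 10
Reactants: 12 (1S,4aS,8aS)-5,5,8a-trimethyl-2-methylidenedecahydronaphthalene-1-carbaldehyde; 15 prop-2-en-1-yl 2-(bromomethyl)prop-2-enoate
Product: 16 prop-2-en-1-yl 4-hydroxy-2-methylidene-4-[(1S,4aS,8aS)-5,5,8a-trimethyl-2-methylidenedecahydronaphthalen-1-yl]butanoate (C4 epimers)
Conditions: Zn dust, THF/sat. aq. NH4Cl, 0 to 25 °C
Reagents that add atoms: none
Why: Barbier allylation: the allylzinc formed from 15 adds to the aldehyde under nearly neutral aqueous conditions and forms C11–C12 with the 2-(alkoxycarbonyl)allyl unit in place; the face selectivity at C11 does not matter because step 11 removes this centre.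

Step 11
Reactants: 16 prop-2-en-1-yl 4-hydroxy-2-methylidene-4-[(1S,4aS,8aS)-5,5,8a-trimethyl-2-methylidenedecahydronaphthalen-1-yl]butanoate
Product: 17 prop-2-en-1-yl 2-methylidene-4-oxo-4-[(1S,4aS,8aS)-5,5,8a-trimethyl-2-methylidenedecahydronaphthalen-1-yl]butanoate
Conditions: Dess–Martin periodinane, pyridine, CH2Cl2, 0 °C
Reagents that add atoms: none
Why: Dess–Martin oxidation converges both C11 epimers on one ketone under conditions mild enough to keep the acrylate double bond out of conjugation with the new ketone.

Step 12
Reactants: 17 prop-2-en-1-yl 2-methylidene-4-oxo-4-[(1S,4aS,8aS)-5,5,8a-trimethyl-2-methylidenedecahydronaphthalen-1-yl]butanoate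
Product: 18 prop-2-en-1-yl (4R)-4-hydroxy-2-methylidene-4-[(1S,4aS,8aS)-5,5,8a-trimethyl-2-methylidenedecahydronaphthalen-1-yl]butanoate
Conditions: (S)-2-methyl-CBS-oxazaborolidine, catecholborane, toluene, −78 to −40 °C
Reagents that add atoms: none
Why: Corey–Bakshi–Shibata reduction: the catalyst distinguishes the bulky ring side (C9) from the CH2 side (C12) and should deliver hydride to give the 11R carbinol, the same sense as Felkin–Anh hydride attack anti to C10 (matched case), while catecholborane leaves the alkenes and the ester alone at this temperature.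

Step 13
Reactants: 18 prop-2-en-1-yl (4R)-4-hydroxy-2-methylidene-4-[(1S,4aS,8aS)-5,5,8a-trimethyl-2-methylidenedecahydronaphthalen-1-yl]butanoate
Product: 19 prop-2-en-1-yl (4R)-4-(acetyloxy)-2-methylidene-4-[(1S,4aS,8aS)-5,5,8a-trimethyl-2-methylidenedecahydronaphthalen-1-yl]butanoate
Conditions: Ac2O, DMAP (cat.), pyridine, CH2Cl2, 0 to 25 °C
Reagents that add atoms: acetic anhydride CC(=O)OC(C)=O
Why: DMAP-catalysed acetylation proceeds with retention at C11 and, done at once, keeps the free carbinol from lactonising onto the allyl ester.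

Step 14
Reactants: 19 prop-2-en-1-yl (4R)-4-(acetyloxy)-2-methylidene-4-[(1S,4aS,8aS)-5,5,8a-trimethyl-2-methylidenedecahydronaphthalen-1-yl]butanoate
Product: 20 (1R)-1-[(1S,4aS,8aS)-5,5,8a-trimethyl-2-methylidenedecahydronaphthalen-1-yl]-2-(2-oxo-2,5-dihydrofuran-3-yl)ethyl acetate (CNP0182424.2)
Conditions: second-generation Grubbs catalyst, RuCl2(SIMes)(PCy3)(=CHPh) (cat.), toluene, 80 °C
Reagents that add atoms: none
Why: Ring-closing metathesis between the 1,1-disubstituted acrylate alkene and the allyl ester should close the alpha-substituted butenolide with loss of ethene, while the hindered exocyclic C8=C17 alkene does not take part and no stereocenter is touched.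

**Compound list**
1 | 2,2,6-trimethylcyclohexanone | CC1CCCC(C)(C)C1=O | starting material
2 | allyl chloroformate | C=CCOC(Cl)=O | starting material
3 | allyl 2,6,6-trimethylcyclohex-1-en-1-yl carbonate | C=CCOC(=O)OC1=C(C)CCCC1(C)C | intermediate
4 | (2R)-2,6,6-trimethyl-2-(prop-2-en-1-yl)cyclohexan-1-one | O=C1C(C)(C)CCC[C@]1(C)CC=C | intermediate
5 | methyl 2-[(1R)-1,3,3-trimethyl-2-oxocyclohexyl]acetate | O=C1C(C)(C)CCC[C@]1(C)CC(=O)OC | intermediate
6 | methyl 2-[(1R)-1,3,3-trimethyl-2-methylidenecyclohexyl]acetate | C=C1C(C)(C)CCC[C@]1(C)CC(=O)OC | intermediate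
7 | 2-chloro-N-methoxy-N-methylacetamide | CON(C)C(=O)CCl | starting material
8 | methyl 4-chloro-3-oxo-2-[(1R)-1,3,3-trimethyl-2-methylidenecyclohexyl]butanoate (C2 epimers, not isolated) | C=C1C(C)(C)CCC[C@]1(C)C(C(=O)OC)C(=O)CCl | intermediate
9 | methyl (1R,4aS,8aS)-5,5,8a-trimethyl-2-oxodecahydronaphthalene-1-carboxylate | O=C1CC[C@H]2C(C)(C)CCC[C@]2(C)[C@H]1C(=O)OC | intermediate
10 | methyl (1S,4aS,8aS)-5,5,8a-trimethyl-2-methylidenedecahydronaphthalene-1-carboxylate | C=C1CC[C@H]2C(C)(C)CCC[C@]2(C)[C@H]1C(=O)OC | intermediate
11 | [(1S,4aS,8aS)-5,5,8a-trimethyl-2-methylidenedecahydronaphthalen-1-yl]methanol | C=C1CC[C@H]2C(C)(C)CCC[C@]2(C)[C@H]1CO | intermediate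
12 | (1S,4aS,8aS)-5,5,8a-trimethyl-2-methylidenedecahydronaphthalene-1-carbaldehyde | C=C1CC[C@H]2C(C)(C)CCC[C@]2(C)[C@H]1C=O | intermediate
13 | 2-(bromomethyl)acrylic acid | OC(=O)C(=C)CBr | starting material
14 | allyl alcohol | OCC=C | starting material
15 | prop-2-en-1-yl 2-(bromomethyl)prop-2-enoate | C=CCOC(=O)C(=C)CBr | intermediate
16 | prop-2-en-1-yl 4-hydroxy-2-methylidene-4-[(1S,4aS,8aS)-5,5,8a-trimethyl-2-methylidenedecahydronaphthalen-1-yl]butanoate (C4 epimers) | C=C1CC[C@H]2C(C)(C)CCC[C@]2(C)[C@H]1C(O)CC(=C)C(=O)OCC=C | intermediate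
17 | prop-2-en-1-yl 2-methylidene-4-oxo-4-[(1S,4aS,8aS)-5,5,8a-trimethyl-2-methylidenedecahydronaphthalen-1-yl]butanoate | C=C1CC[C@H]2C(C)(C)CCC[C@]2(C)[C@H]1C(=O)CC(=C)C(=O)OCC=C | intermediate
18 | prop-2-en-1-yl (4R)-4-hydroxy-2-methylidene-4-[(1S,4aS,8aS)-5,5,8a-trimethyl-2-methylidenedecahydronaphthalen-1-yl]butanoate | C=C1CC[C@H]2C(C)(C)CCC[C@]2(C)[C@H]1[C@@H](CC(=C)C(=O)OCC=C)O | intermediate
19 | prop-2-en-1-yl (4R)-4-(acetyloxy)-2-methylidene-4-[(1S,4aS,8aS)-5,5,8a-trimethyl-2-methylidenedecahydronaphthalen-1-yl]butanoate | C=C1CC[C@H]2C(C)(C)CCC[C@]2(C)[C@H]1[C@@H](CC(=C)C(=O)OCC=C)OC(C)=O | intermediate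
20 | (1R)-1-[(1S,4aS,8aS)-5,5,8a-trimethyl-2-methylidenedecahydronaphthalen-1-yl]-2-(2-oxo-2,5-dihydrofuran-3-yl)ethyl acetate | C=C1CC[C@H]2C(C)(C)CCC[C@]2(C)[C@H]1[C@@H](CC1=CCOC1=O)OC(C)=O | target

Total steps: 14. Longest linear sequence: 13 (steps 1–8 and 10–14); step 9 is a one-step side branch.

**Steps most likely to fail**

Step 5. The C7 radical may take hydrogen from Bu3SnH before it closes the ring, or the acylation may stall in the flask through proton transfer between the hindered enolate and 7. The fallback closes ring B by a polar route and sets out from 6. Hydroboration of 6 with 9-BBN and iodination of the borane (I2, NaOMe) would give methyl 2-[(1R,2S)-2-(iodomethyl)-1,3,3-trimethylcyclohexyl]acetate F1; both C5 epimers are expected from the monocyclic alkene, and the one shown is wanted. Acylation of its ester enolate (LiN(i-Pr)2, then N-methoxy-N-methylacetamide) would give methyl 2-[(1R,2S)-2-(iodomethyl)-1,3,3-trimethylcyclohexyl]-3-oxobutanoate F2. NaH and then n-BuLi would form the dianion, whose terminal carbanion (C7) displaces iodide from C6 in a 6-exo-tet closure. This returns to the route at 9, the cis-fused epimer being removed by chromatography.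

Step 4. Methylene transfer may fail for steric reasons at a carbonyl flanked by two quaternary carbons. The fallback methylenates before the ester exists, so that a small organolithium can be used, and sets out from 4. Me3SiCH2Li would add to the ketone to give (2R)-2,6,6-trimethyl-2-(prop-2-en-1-yl)-1-[(trimethylsilyl)methyl]cyclohexan-1-ol F3, and KH would complete the Peterson olefination to (1R)-1,3,3-trimethyl-2-methylidene-1-(prop-2-en-1-yl)cyclohexane F4. OsO4 (cat.)/NaIO4 should cleave only the unhindered monosubstituted alkene to 2-[(1R)-1,3,3-trimethyl-2-methylidenecyclohexyl]acetaldehyde F5. Pinnick oxidation (NaClO2, NaH2PO4, 2-methyl-2-butene) would give 2-[(1R)-1,3,3-trimethyl-2-methylidenecyclohexyl]acetic acid F6, and MeI/K2CO3 returns to the route at 6.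

Step 6. Enolisation or titanium chelation of the beta-keto ester may stop the methylenation, or the new alkene may migrate into conjugation with the ester. The fallback is a two-stage Peterson olefination and sets out from 9. The weakly basic organocerium reagent from Me3SiCH2MgCl and CeCl3 should add to the ketone faster than to the ester and give methyl (1R,4aS,8aS)-2-hydroxy-5,5,8a-trimethyl-2-[(trimethylsilyl)methyl]decahydronaphthalene-1-carboxylate F7. Acid-induced elimination (aq. HF, MeCN) then returns to the route at 10.

Further compounds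
F1 | step 5 | methyl 2-[(1R,2S)-2-(iodomethyl)-1,3,3-trimethylcyclohexyl]acetate | IC[C@H]1C(C)(C)CCC[C@]1(C)CC(=O)OC
F2 | step 5 | methyl 2-[(1R,2S)-2-(iodomethyl)-1,3,3-trimethylcyclohexyl]-3-oxobutanoate | IC[C@H]1C(C)(C)CCC[C@]1(C)C(C(C)=O)C(=O)OC
F3 | step 4 | (2R)-2,6,6-trimethyl-2-(prop-2-en-1-yl)-1-[(trimethylsilyl)methyl]cyclohexan-1-ol | C[Si](C)(C)CC1(O)C(C)(C)CCC[C@]1(C)CC=C
F4 | step 4 | (1R)-1,3,3-trimethyl-2-methylidene-1-(prop-2-en-1-yl)cyclohexane | C=C1C(C)(C)CCC[C@]1(C)CC=C
F5 | step 4 | 2-[(1R)-1,3,3-trimethyl-2-methylidenecyclohexyl]acetaldehyde | C=C1C(C)(C)CCC[C@]1(C)CC=O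
F6 | step 4 | 2-[(1R)-1,3,3-trimethyl-2-methylidenecyclohexyl]acetic acid | C=C1C(C)(C)CCC[C@]1(C)CC(=O)O
F7 | step 6 | methyl (1R,4aS,8aS)-2-hydroxy-5,5,8a-trimethyl-2-[(trimethylsilyl)methyl]decahydronaphthalene-1-carboxylate | C[Si](C)(C)CC1(O)CC[C@H]2C(C)(C)CCC[C@]2(C)[C@H]1C(=O)OC
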